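**Retrosynthetic overview**

1. The C3 acetate and C6 4-hydroxybenzoate are put on last. The C6 allylic alcohol comes from Luche reduction of a C6 enone, the C7=C8 bond from Saegusa–Ito oxidation of the C6 ketone, and the C4 carbinol from isopropyl addition to a C4 ketone.
2. The strategy rests on the seven-membered ring (C1, C5, C6, C7, C8, C9, C10). Its oxygenated carbons C6 and C10 flank the C1–C5 ring fusion and are joined by C7–C8(CH3)–C9, the pattern of a cyclohepta-1,4-diene bis(silyl enol ether).
3. Key disconnection: that ring is opened back to a cis-dialkenylcyclopropane spanning C1, C5 and C10 ([3,3] shift; forms C7–C8, breaks C5–C10).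
4. The cyclopropane and the five-membered ring (C1–C5) come together from one Rh-catalysed intramolecular cyclopropanation of a silyloxyvinyl diazoketone onto the C1=C10 silyl enol ether, which sets quaternary C1. The C3 oxygen is added on this rigid bicycle.
5. The diazo substrate comes from a Mukaiyama–Michael union of silylated diazoacetylacetone with 2-methylhexa-1,4-dien-3-one. Ring order: five-membered ring with cyclopropane first, seven-membered ring second.

Key step: step 9

Convention: atom numbers are those of the target (C1 quaternary ring-fusion carbon with CH3, C2 CH2, C3, C4, C5 ring-fusion CH, C6, C7=C8(CH3), C9, C10). "β" is the face of the bicycle that carries the C1 methyl, "α" the other face. The target is 3β-OAc, 4β-OH (4α-isopropyl), 5β-H, 6α-aroyloxy, 10β-OH.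

Assumption: Rh2(S-PTAD)4 is taken to give the enantiomer drawn for 10; if the sense of induction is the opposite, Rh2(R-PTAD)4 is used instead.

**Route**

Step 1
Reactants: 1 (E)-crotonaldehyde; 2 isopropenylmagnesium bromide
Product: 3 (E)-2-methylhexa-1,4-dien-3-ol (racemic)
Conditions: THF, −78 → 0 °C; H2O work-up
Reagents that add atoms: none
Why: Grignard 1,2-addition of the alkenyl nucleophile to the enal; the carbinol centre is racemic and is removed in step 2.

Step 2
Reactants: 3 (E)-2-methylhexa-1,4-dien-3-ol
Product: 4 (E)-2-methylhexa-1,4-dien-3-one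
Conditions: MnO2 (activated), CH2Cl2, 20 °C; filtered and used at once as a solution
Reagents that add atoms: none
Why: Allylic oxidation of the doubly allylic alcohol under neutral conditions gives the cross-conjugated dienone, which is volatile and polymerisable and so is not stored.

Step 3
Reactants: 5 pentane-2,4-dione
Product: 6 3-diazopentane-2,4-dione
Conditions: 4-AcNHC6H4SO2N3, Et3N, MeCN, 0 → 20 °C
Reagents that add atoms: 4-acetamidobenzenesulfonyl azide, CC(=O)Nc1ccc(cc1)S(=O)(=O)N=[N+]=[N-]
Why: Regitz diazo transfer to the activated methylene of a 1,3-diketone.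

Step 4
Reactants: 6 3-diazopentane-2,4-dione
Product: 7 3-diazo-4-(triethylsilyloxy)pent-4-en-2-one
Conditions: Et3SiOTf (1.05 equiv), Et3N, CH2Cl2, 0 °C
Reagents that add atoms: triethylsilyl triflate, CC[Si](CC)(CC)OS(=O)(=O)C(F)(F)F
Why: Soft enolisation and O-silylation of one acetyl group; the diketone is symmetric, so the regiochemistry is unambiguous.

Step 5
Reactants: 7 3-diazo-4-(triethylsilyloxy)pent-4-en-2-one; 4 (E)-2-methylhexa-1,4-dien-3-one
Product: 8 (7Z,9E)-3-diazo-7-methyl-8-(triethylsilyloxy)undeca-7,9-diene-2,4-dione (chain numbering; the new silyl enol ether is the future C1=C10 bond)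
Conditions: Zn(OTf)2 (3 mol %), CH2Cl2, 0 → 20 °C
Reagents that add atoms: none
Why: Lewis-acid-catalysed vinylogous Mukaiyama–Michael addition of the enol ether CH2 to the unsubstituted methylene terminus of the dienone forms C2–C3, and silyl transfer fixes the tetrasubstituted enol ether regiospecifically; the s-cis enone in the closed transition state should give the Z isomer (O cis to the new CH2).

Step 6
Reactants: 8 (7Z,9E)-3-diazo-7-methyl-8-(triethylsilyloxy)undeca-7,9-diene-2,4-dione
Product: 9 (7Z,9E)-3-diazo-7-methyl-8-(triethylsilyloxy)-2-(triisopropylsilyloxy)undeca-1,7,9-trien-4-one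
Conditions: LiN(SiMe3)2, THF, −78 °C; i-Pr3SiOTf, −78 → −40 °C
Reagents that add atoms: triisopropylsilyl triflate, CC(C)[Si](C(C)C)(C(C)C)OS(=O)(=O)C(F)(F)F
Why: Kinetic deprotonation takes the acetyl CH3 in preference to the more hindered C3 methylene, and O-silylation gives the silyloxyvinyl diazoketone; the bulky triisopropylsilyl group is chosen so that the C6 oxygen outlasts the triethylsilyl group on the C10 oxygen later.

Step 7
Reactants: 9 (7Z,9E)-3-diazo-7-methyl-8-(triethylsilyloxy)-2-(triisopropylsilyloxy)undeca-1,7,9-trien-4-one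
Product: 10 bicyclo[3.1.0]hexan-4-one (target numbering) with the cyclopropane C1–C5–C10 on the α face of the five-membered ring: C1 methyl (β), C5 1-(triisopropylsilyloxy)vinyl (β), C10 triethylsilyloxy (endo) and (E)-prop-1-enyl (exo, cis to the C1 methyl and the C5 silyloxyvinyl group); single enantiomer as in the SMILES
Conditions: Rh2(S-PTAD)4 {dirhodium tetrakis[(S)-(1-adamantyl)(phthalimido)acetate]} (1 mol %), hexanes/PhCF3, slow addition of 9, −40 → 0 °C; kept cold
Reagents that add atoms: none
Why: Intramolecular cyclopropanation by the rhodium vinylcarbenoid (donor silyloxyvinyl, acceptor C4 ketone) on the electron-rich C1=C10 enol ether forms C5–C1 and C5–C10. It is stereospecific: the Z enol ether puts the propenyl group cis to the C1 methyl, and the tether forces the silyloxyvinyl group exo. The chiral carboxylate catalyst selects the alkene face and so sets C1 (with C5 and C10).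

Step 8
Reactants: 10 the cyclopropane from step 7
Product: 12 the 3β-(triethylsilyloxy) derivative of 10 (C3–O cis to the C1 methyl and anti to the cyclopropane; all else as in 10), via potassium 3-alkoxide 11 (not isolated)
Conditions: KN(SiMe3)2, THF, −78 °C; 2-(phenylsulfonyl)-3-phenyloxaziridine, −78 °C; Et3SiCl, −78 → −20 °C
Reagents that add atoms: 2-(phenylsulfonyl)-3-phenyloxaziridine, O=S(=O)(c1ccccc1)N1OC1c1ccccc1; triethylsilyl chloride, CC[Si](CC)(CC)Cl
Why: C3 is the only enolisable position (C5 is quaternary), and N-sulfonyloxaziridine oxidation of the potassium enolate occurs on the face opposite the cyclopropane, whose endo C10 substituent covers the α face, so the C3 oxygen ends cis to the C1 methyl; the alkoxide is silylated in the same flask to limit handling of the thermally labile cyclopropane.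

Step 9
Reactants: 12 the 3β-(triethylsilyloxy) cyclopropane
Product: 13 hydroazulen-4-one bis(silyl enol ether): C4 ketone, C5=C6–OSi(i-Pr)3, C9=C10–OSiEt3, 3β-OSiEt3, C1 methyl (β), C8 methyl (α, trans to the C1 methyl)
Conditions: PhMe, 110 °C, acid-free glassware
Reagents that add atoms: none
Why: Thermal [3,3]-sigmatropic shift of the cis-dialkenylcyclopropane through the boat transition state: C7 bonds to C8 as the push–pull C5–C10 bond (C10 silyloxy donor, C4 carbonyl acceptor) breaks and the π bonds move to C5=C6 and C9=C10. The closest known reaction is the divinylcyclopropane–cycloheptadiene rearrangement of silyloxy-substituted vinylcyclopropanes. The seven-membered ring (C1, C5, C6, C7, C8, C9, C10) is closed by pericyclic ring expansion of the three-membered ring, the new σ bond joining the two alkene termini, so no exo or endo cyclisation mode is involved. The one new stereocentre, C8, is set by the boat geometry together with the E-propenyl group (methyl outward, hence trans to the C1 methyl) and is removed again in step 17; C1 and C3 are not touched. The step needs the two alkenyl groups cis on the cyclopropane, which the Z enol ether of 8 and the stereospecific cyclopropanation supply; the C1 methyl that points into the boat is expected to slow the shift enough for 12 to be handled cold, hence the heating. Should any C10 epimer be present, reversible heterolysis of the donor–acceptor bond offers it a path to the same product.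

Step 10
Reactants: 13 the bis(silyl enol ether)
Product: 14 the C10 ketone (C9 now CH2): C4 ketone, C5=C6–OSi(i-Pr)3, 3β-OSiEt3, 8α-methyl
Conditions: 1 % aq. oxalic acid, THF, 0 °C
Reagents that add atoms: none
Why: Mild acid hydrolysis by C-protonation at C9 cleaves only the electron-rich simple enol ether; the vinylogous triisopropylsilyl ester (C5 deactivated by the C4 carbonyl, hindered silicon) and the alkyl triethylsilyl ether next to a carbonyl should survive.

Step 11
Reactants: 14 the C10 ketone
Product: 15 the 10β-alcohol (OH cis to the C1 methyl)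
Conditions: NaBH4, EtOH/THF, −20 → 0 °C
Reagents that add atoms: none
Why: Borohydride reduces the isolated C10 ketone and not the vinylogous-ester carbonyl at C4; hydride enters anti to the angular C1 methyl, as in borohydride reductions of ketones next to an angular methyl group (17-oxo steroids), giving the hydroxyl cis to that methyl.

Step 12
Reactants: 15 the 10β-alcohol
Product: 16 the 10β-tert-butyldimethylsilyl ether
Conditions: t-BuMe2SiOTf, 2,6-lutidine, CH2Cl2, −78 → 0 °C
Reagents that add atoms: tert-butyldimethylsilyl triflate, CC(C)(C)[Si](C)(C)OS(=O)(=O)C(F)(F)F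
Why: Silyl triflate with a weak hindered base silylates the neopentyl secondary alcohol without enolising the ketone; this group stays until the last step.

Step 13
Reactants: 16 the 10β-silyl ether; 17 isopropylmagnesium chloride
Product: 18 the C4 tertiary alcohol: 4β-OH, 4α-isopropyl, C5=C6–OSi(i-Pr)3 retained, 3β-OSiEt3, 10β-OSiMe2t-Bu
Conditions: CeCl3 (anhydrous), THF, −78 °C; pH 7 buffer
Reagents that add atoms: none
Why: Organocerium 1,2-addition to the vinylogous-ester carbonyl (cerium suppresses enolisation and β-hydride reduction); the nucleophile enters anti to the adjacent 3β-silyloxy group, so the new hydroxyl is cis to the C3 oxygen and the isopropyl group is α.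

Step 14
Reactants: 18 the C4 tertiary alcohol
Product: 19 the cis-fused keto diol: C6 ketone, 5β-H, 3β-OH, 4β-OH, 4α-isopropyl, 10β-OSiMe2t-Bu, 8α-methyl
Conditions: Bu4NF, AcOH (1:1), THF, −40 → 0 °C
Reagents that add atoms: none
Why: Fluoride cleaves the silyl enol ether and the resulting enolate is protonated at C5 from the β face, opposite the adjacent isopropyl group, giving the cis ring fusion under kinetic control. The acetic acid buffer guards against retro-aldol cleavage, and acid is avoided because the tertiary allylic alcohol next to an enol ether would eliminate in the Stork–Danheiser sense. The triethylsilyl ether is cleaved as well, while the hindered neopentyl tert-butyldimethylsilyl ether is expected to remain.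

Step 15
Reactants: 19 the keto diol
Product: 20 the 3β-acetate (4β-OH free)
Conditions: Ac2O, pyridine, DMAP (cat.), CH2Cl2, 0 °C
Reagents that add atoms: acetic anhydride, CC(=O)OC(C)=O
Why: Acylation takes the secondary C3 hydroxyl and leaves the hindered tertiary C4 hydroxyl.

Step 16
Reactants: 20 the 3β-acetate
Product: 21 the C6=C7 trimethylsilyl enol ether with the C4 hydroxyl capped as trimethylsilyl ether
Conditions: Me3SiOTf, Et3N, CH2Cl2, −78 → 0 °C; used crude
Reagents that add atoms: trimethylsilyl triflate, C[Si](C)(C)OS(=O)(=O)C(F)(F)F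
Why: Soft enolisation goes toward C7 because the C5 hydrogen sits between two quaternary carbons; silylating the tertiary hydroxyl at the same time removes the aldol hydroxyl from play.

Step 17
Reactants: 21 the silyl enol ether
Product: 22 the C7=C8 enone: C6 ketone, C8 methyl on the alkene, 4β-OSiMe3, 3β-OAc, 10β-OSiMe2t-Bu, 5β-H
Conditions: Pd(OAc)2 (1.1 equiv), MeCN, 20 °C
Reagents that add atoms: none
Why: Saegusa–Ito oxidation: the palladium enolate bound at C7 loses the C8 hydrogen, the only β-hydrogen available, which also removes the temporary C8 stereocentre.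

Step 18
Reactants: 22 the enone
Product: 23 the 6α-allylic alcohol (C6–H β, cis to H5)
Conditions: NaBH4, CeCl3·7H2O, MeOH, −40 °C; NaHCO3 quench
Reagents that add atoms: none
Why: Luche 1,2-reduction; hydride attacks C6 from the β face, the side of H5 and the convex face of the cis-fused bicycle, away from the quaternary C4 branch, so the hydroxyl is α. The buffered quench is meant to keep the tertiary trimethylsilyl ether, whose loss would be harmless.

Step 19
Reactants: 24 4-hydroxybenzoic acid
Product: 26 4-(tert-butyldimethylsilyloxy)benzoic acid, via bis-silyl derivative 25 (not isolated)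
Conditions: t-BuMe2SiCl (2.2 equiv), imidazole, DMF, 20 °C; then AcOH/THF/H2O, 20 °C
Reagents that add atoms: tert-butyldimethylsilyl chloride, CC(C)(C)[Si](C)(C)Cl
Why: Silylation of both the phenol and the acid, then selective hydrolysis of the much more labile silyl ester.

Step 20
Reactants: 23 the 6α-allylic alcohol; 26 4-(tert-butyldimethylsilyloxy)benzoic acid
Product: 27 the protected diester: 6α-[4-(tert-butyldimethylsilyloxy)benzoyloxy], 3β-OAc, 4β-OSiMe3, 10β-OSiMe2t-Bu
Conditions: 2,4,6-Cl3C6H2COCl, Et3N, PhMe, 20 °C; then DMAP, 20 → 40 °C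
Reagents that add atoms: none
Why: Yamaguchi esterification acylates the hindered secondary allylic alcohol through the mixed anhydride and acylpyridinium ion; the tertiary oxygen is not acylated.

Step 21
Reactants: 27 the protected diester
Product: 28 CNP0146780.2 (target)
Conditions: HF·pyridine, pyridine, THF, 0 → 25 °C
Reagents that add atoms: none
Why: Buffered fluoride removes the aryl and C10 tert-butyldimethylsilyl groups and the C4 trimethylsilyl group without touching the acetate or the allylic benzoate.

**Compound list**

1 | (E)-crotonaldehyde | C/C=C/C=O | starting material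
2 | isopropenylmagnesium bromide | CC(=C)[Mg]Br | starting material
3 | (E)-2-methylhexa-1,4-dien-3-ol (racemic) | C/C=C/C(O)C(C)=C | intermediate
4 | (E)-2-methylhexa-1,4-dien-3-one | C/C=C/C(=O)C(C)=C | intermediate
5 | pentane-2,4-dione | CC(=O)CC(C)=O | starting material
6 | 3-diazopentane-2,4-dione | CC(=O)C(=[N+]=[N-])C(C)=O | intermediate
7 | 3-diazo-4-(triethylsilyloxy)pent-4-en-2-one | CC(=O)C(=[N+]=[N-])C(=C)O[Si](CC)(CC)CC | intermediate
8 | (7Z,9E)-3-diazo-7-methyl-8-(triethylsilyloxy)undeca-7,9-diene-2,4-dione | CC(=O)C(=[N+]=[N-])C(=O)CC/C(C)=C(\O[Si](CC)(CC)CC)/C=C/C | intermediate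
9 | (7Z,9E)-3-diazo-7-methyl-8-(triethylsilyloxy)-2-(triisopropylsilyloxy)undeca-1,7,9-trien-4-one | C=C(O[Si](C(C)C)(C(C)C)C(C)C)C(=[N+]=[N-])C(=O)CC/C(C)=C(\O[Si](CC)(CC)CC)/C=C/C | intermediate
10 | bicyclo[3.1.0]hexan-4-one, cyclopropane C1–C5–C10; C1 methyl, C5 1-(triisopropylsilyloxy)vinyl, C10 endo-triethylsilyloxy and exo-(E)-propenyl | C=C(O[Si](C(C)C)(C(C)C)C(C)C)[C@@]12C(=O)CC[C@]1(C)[C@@]2(O[Si](CC)(CC)CC)/C=C/C | intermediate
11 | potassium 3β-alkoxide of 10 (not isolated) | C=C(O[Si](C(C)C)(C(C)C)C(C)C)[C@@]12C(=O)[C@@H]([O-])C[C@]1(C)[C@@]2(O[Si](CC)(CC)CC)/C=C/C.[K+] | intermediate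
12 | 3β-(triethylsilyloxy) derivative of 10 (precursor of the key step) | C=C(O[Si](C(C)C)(C(C)C)C(C)C)[C@@]12C(=O)[C@@H](O[Si](CC)(CC)CC)C[C@]1(C)[C@@]2(O[Si](CC)(CC)CC)/C=C/C | intermediate
13 | hydroazulen-4-one bis(silyl enol ether): C5=C6–OSi(i-Pr)3, C9=C10–OSiEt3, 3β-OSiEt3, 8α-methyl (product of the key step) | CC[Si](CC)(CC)O[C@H]1C[C@]2(C)C(O[Si](CC)(CC)CC)=C[C@H](C)CC(O[Si](C(C)C)(C(C)C)C(C)C)=C2C1=O | intermediate
14 | C10 ketone: C4 ketone, C5=C6–OSi(i-Pr)3, 3β-OSiEt3, 8α-methyl | CC[Si](CC)(CC)O[C@H]1C[C@]2(C)C(=O)C[C@H](C)CC(O[Si](C(C)C)(C(C)C)C(C)C)=C2C1=O | intermediate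
15 | 10β-alcohol of 14 | CC[Si](CC)(CC)O[C@H]1C[C@]2(C)[C@@H](O)C[C@H](C)CC(O[Si](C(C)C)(C(C)C)C(C)C)=C2C1=O | intermediate
16 | 10β-tert-butyldimethylsilyl ether of 15 | CC[Si](CC)(CC)O[C@H]1C[C@]2(C)[C@@H](O[Si](C)(C)C(C)(C)C)C[C@H](C)CC(O[Si](C(C)C)(C(C)C)C(C)C)=C2C1=O | intermediate
17 | isopropylmagnesium chloride | CC(C)[Mg]Cl | starting material
18 | C4 tertiary alcohol: 4β-OH, 4α-isopropyl, C5=C6–OSi(i-Pr)3, 3β-OSiEt3, 10β-OSiMe2t-Bu | CC[Si](CC)(CC)O[C@H]1C[C@]2(C)[C@@H](O[Si](C)(C)C(C)(C)C)C[C@H](C)CC(O[Si](C(C)C)(C(C)C)C(C)C)=C2[C@]1(O)C(C)C | intermediate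
19 | cis-fused keto diol: C6 ketone, 5β-H, 3β-OH, 4β-OH, 10β-OSiMe2t-Bu | O[C@H]1C[C@]2(C)[C@@H](O[Si](C)(C)C(C)(C)C)C[C@H](C)CC(=O)[C@@H]2[C@]1(O)C(C)C | intermediate
20 | 3β-acetate of 19 | CC(=O)O[C@H]1C[C@]2(C)[C@@H](O[Si](C)(C)C(C)(C)C)C[C@H](C)CC(=O)[C@@H]2[C@]1(O)C(C)C | intermediate
21 | C6=C7 trimethylsilyl enol ether, 4β-OSiMe3 | CC(=O)O[C@H]1C[C@]2(C)[C@@H](O[Si](C)(C)C(C)(C)C)C[C@H](C)C=C(O[Si](C)(C)C)[C@@H]2[C@]1(O[Si](C)(C)C)C(C)C | intermediate
22 | C7=C8 enone (C6 ketone), 4β-OSiMe3 | CC(=O)O[C@H]1C[C@]2(C)[C@@H](O[Si](C)(C)C(C)(C)C)CC(C)=CC(=O)[C@@H]2[C@]1(O[Si](C)(C)C)C(C)C | intermediate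
23 | 6α-allylic alcohol | CC(=O)O[C@H]1C[C@]2(C)[C@@H](O[Si](C)(C)C(C)(C)C)CC(C)=C[C@H](O)[C@@H]2[C@]1(O[Si](C)(C)C)C(C)C | intermediate
24 | 4-hydroxybenzoic acid | OC(=O)c1ccc(O)cc1 | starting material
25 | tert-butyldimethylsilyl 4-(tert-butyldimethylsilyloxy)benzoate (not isolated) | CC(C)(C)[Si](C)(C)Oc1ccc(cc1)C(=O)O[Si](C)(C)C(C)(C)C | intermediate
26 | 4-(tert-butyldimethylsilyloxy)benzoic acid | CC(C)(C)[Si](C)(C)Oc1ccc(cc1)C(=O)O | intermediate
27 | protected diester: 6α-[4-(tert-butyldimethylsilyloxy)benzoyloxy], 3β-OAc, 4β-OSiMe3, 10β-OSiMe2t-Bu | CC(=O)O[C@H]1C[C@]2(C)[C@@H](O[Si](C)(C)C(C)(C)C)CC(C)=C[C@H](OC(=O)c3ccc(O[Si](C)(C)C(C)(C)C)cc3)[C@@H]2[C@]1(O[Si](C)(C)C)C(C)C | intermediate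
28 | CNP0146780.2 | CC(=O)O[C@H]1C[C@]2(C)[C@@H](O)CC(C)=C[C@H](OC(=O)c3ccc(O)cc3)[C@@H]2[C@]1(O)C(C)C | target

**Step count and risks**

Total steps: 21. Longest linear sequence: 18 steps (1, 2, 5–18, 20, 21 from crotonaldehyde; equally 3–18, 20, 21 from pentane-2,4-dione).

Steps most likely to fail:

1. Step 9 (key step). The donor–acceptor C5–C10 bond may break heterolytically faster than the concerted shift, with reclosure to a five-membered ring (C7–C10 cyclopentene or O4–C10 dihydrofuran); at the temperature needed, a homodienyl 1,5-hydrogen shift from the inward C1 methyl may also compete. The fallback makes the same two bond changes stepwise and ionically. It sets out from 12: Bu4NF (1.0 equiv), THF, −78 °C cleaves the cyclopropyl triethylsilyl ether at C10, and the cyclopropanolate opens in the retro-aldol sense to the tetrabutylammonium dienolate of the C1 crotonyl ketone F1. On warming, the C7 terminus of the dienolate adds to C8 of the crotonyl enone (seven-membered vinylogous Michael closure), and protonation at C9 gives ketone 14 and, if the new centre forms the other way, the C8 epimer of 14 F2; both serve, because C8 becomes trigonal in step 17. The fallback returns to the route at 14.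

2. Step 7. Face discrimination by the chiral catalyst may be poor, or may be eroded if bond formation becomes stepwise through a zwitterion. The fallback is resolution in place of asymmetric catalysis. It sets out from 9: decomposition with achiral Rh2(OAc)4 gives racemic 10, the racemate is taken through steps 8–10, and racemic 14 (a stable ketone) is separated by preparative chromatography on a chiral stationary phase. It returns to the route at 14 and makes no compound outside the list (entry F0).

3. Step 13. The hindered, deactivated C4 carbonyl may be enolised at C3 or reduced by β-hydride transfer from the secondary organometallic, or the reagent may attack silicon instead of carbon. The fallback uses an sp2 nucleophile without β-hydrogens and then saturates it. It sets out from 16: isopropenylmagnesium bromide 2 with CeCl3 in THF at −78 °C gives the isopropenyl carbinol F3, and H2 with RhCl(PPh3)3 in benzene hydrogenates only the 1,1-disubstituted alkene (the tetrasubstituted enol ether is inert). It returns to the route at 18.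

**Further compounds**

F0 | step 7 | none | none
F1 | step 9 | tetrabutylammonium dienolate of the ring-opened C1 crotonyl ketone (five-membered ring C1–C5; C4 enolate, C5 1-(triisopropylsilyloxy)vinyl, 3β-OSiEt3) | CC[Si](CC)(CC)O[C@H]1C[C@](C)(C(=O)/C=C/C)C(C(=C)O[Si](C(C)C)(C(C)C)C(C)C)=C1[O-].CCCC[N+](CCCC)(CCCC)CCCC
F2 | step 9 | C8 epimer of 14 (8β-methyl) | CC[Si](CC)(CC)O[C@H]1C[C@]2(C)C(=O)C[C@@H](C)CC(O[Si](C(C)C)(C(C)C)C(C)C)=C2C1=O
F3 | step 13 | isopropenyl carbinol: 4β-OH, 4α-isopropenyl analogue of 18 | CC[Si](CC)(CC)O[C@H]1C[C@]2(C)[C@@H](O[Si](C)(C)C(C)(C)C)C[C@H](C)CC(O[Si](C(C)C)(C(C)C)C(C)C)=C2[C@]1(O)C(C)=C
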